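The rate constants are made up; the run is a simulation.

In this flask each electrophile that reacts takes up one protic impurity or one nucleophile, so electrophile used equals impurity used plus nucleophile used.

    acid set free + free base ⇌ salt of the base (K1 = 1.7 × 10⁵ M⁻¹, k1 = 2.3 M⁻¹ s⁻¹)
    electrophile + nucleophile → acid set free + product (k2 = 0.031 M⁻¹ s⁻¹)
    nucleophile + acid set free ⇌ protonated nucleophile, settled at all times (K3 = 530 M⁻¹)
    electrophile + protic impurity → quenched substrate (k4 = 0.21 M⁻¹ s⁻¹)
    solid nucleophile ⇌ nucleophile, rate k5*(cs5 - [nucleophile]) while solid is left; crystals form when [nucleophile] > cs5 (cs5 = 2.5 mM, k5 = 0.0048 s⁻¹)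

electrophile 20 mM; free base 40.0 mM; solid nucleophile 16.0 mM; protic impurity 4.00 mM; time 8.0 h

1. part of the electrophile that has reacted at 8.0 h
2. share of free nucleophile in free nucleophile and protonated nucleophile together, at 8.0 h

- as a solid, counted per litre of solution: solid nucleophile
- at the start none of the solid nucleophile is in solution
- run time (flask): 8.0 h

I name the cover 100%: protic impurity plus solid nucleophile charged, per electrophile charged, the ceiling on the part reacted. The flask has a full ceiling, and the reaction with electrophile alone halves nucleophile in 0.31 h, short against 8.0 h. Yet I expect electrophile to remain.

The two clear up because dissolved nucleophile stays near solubility, 12.5% of the electrophile charge. Electrophile then decays pseudo-first-order, with a half-life of 2.48 h, longer than that of nucleophile. Electrophile at its charge halves protic impurity in 0.0458 h, shorter than that half-life, so I take off the whole impurity charge first, 20.0% of the electrophile charge.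

First round, electrophile left at solubility:

8.59%

Its mean over the run is 32.0%. I put that back in. Dissolution against consumption holds the level at this share of solubility:

96.0%

Second round, electrophile left:

9.38%

So I commit to 90.6% reacted. That asks for 82.6% of the electrophile charge in nucleophile, against 80.0% charged, so the solid ends early and my figure runs slightly high.

The forecast gives 89.7% and 99.7%, below my figure for the part reacted, with the solid “running out only near the end”.

The flask gives 90.2% and 99.7%.

The flask has not come to rest at 8.0 h, since it stands below its cover. Solid nucleophile is at 0%, electrophile at 9.81%, and nucleophile at 1.96 mM, which is 9.78% of the electrophile charge. The neighbour flask with 6.4 mM of solid nucleophile has a cover of 52.0%, reaches 52.0%, and keeps 0.00128 mM of nucleophile. In the flask itself, 80.0 h brings product from 70.2% to 79.4% and the part reacted to 99.4%.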